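The cold hours were where I began when you asked me for a quick number, since eta and epsilon sit 20 h at −10 °C and then have 5.00 h warm.

common to all: D 25 mM; G 0.77 mM; time 25 h

|  | J | L | remark | temperature |
|---|---|---|---|---|
| eta | 0.25 M | 0.175 M (fed, over 20 h) | the addition at −10 °C, then warmed to 20 °C; the feed brings no volume worth counting |  |
| epsilon | 0.25 M | 0.175 M | everything together at the start at −10 °C, warmed to 20 °C at 20 h |  |
| gamma | 0.25 M (fed, over 20 h) | 0.175 M | all else is in the flask from the start; the feed brings no volume worth counting | 20 °C |
| beta | 0.25 M | 0.175 M | everything together at the start | 20 °C |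

* the best flask by amount of X, in percent of the J charged; "all alike" if 1.5 percentage points covers them all (eta / epsilon / gamma / beta / all alike)
* amount of X at the end, in percent of the J charged, eta
* amount of X at the end, in percent of the J charged, epsilon
* amount of X at the end, in percent of the J charged, gamma
* amount of X at the end, in percent of the J charged, beta

- the list of constants is for 20 °C, to be carried to other temperatures by the activation energies and enthalpies

    J + D ⇌ D + Z (K1 = 0.16, k1 = 150 /M/h, Ea1 = 51.0 kJ/mol, ΔH1 = 9.00 kJ/mol)
    G + Z ⇌ G.Z (K2 = 380 /M, k2 = 1100 /M/h, Ea2 = 37.0 kJ/mol, ΔH2 = −6.00 kJ/mol)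
    L + G.Z → G + X (k3 = 110 /M/h, Ea3 = 63.0 kJ/mol)
    D → E (k4 = 0.23 /h, Ea4 = 100 kJ/mol)
    (constants at 20 °C)

D turns J reversibly into Z, G takes up Z as G.Z, L carries G.Z on to X and frees G, and D dies meanwhile into E. With the charges of beta at 20 °C, G.Z had a half-life of 2.2 min against L, and J one of 0.18 h on the forward rate of its step, both far shorter than the warm stretch . So I took these fast steps as keeping pace and reckoned with what they left free.

The hours G needs at full load, with L as charged, to turn over an amount equal to the J charged came to 16.9 h, and this I called the working time. G was not at full load, though. J and Z in balance gave 34.5 mM of Z, and G stood half loaded at 1/K2 + k3·L/k2, which is 20.1 mM, so its load was 63.1%.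

The warm stretch divided by the working time, times the load, gave 18.7% of the J charged for eta and epsilon. In the cold, step 3 ran at 0.0525 of its warm speed, which at full load and with L as charged came to 6.23%. I committed to 18.7% to 24.9% for both.

For beta, over the whole time at 20 °C, the same sum gave 93.6%, more than the 70.0% that L, the limiting reagent, allows. D has a half-life of 3.01 h at 20 °C and gamma gets its J by a feed, so the sum did not carry over, and I gave no number for beta or gamma.

Your forecast said 18.5% for eta, 20% for epsilon, 35% for gamma and 46% for beta, with beta best, and held for the cold flasks that “L dosing hardly matters”. My lower figure stood just above yours for eta.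

The simulation gave 18.4% for eta, 20.0% for epsilon, 37.5% for gamma and 50.7% for beta, with beta best. Eta and epsilon lay 1.6 percentage points apart, and each result stood within your range.

In eta, X rose from 2.48% after 20.0 h to 18.4% after 25.0 h, a warm gain of 16 points against my 18.7%. The neighbouring flask was eta with G cut to 3.1 × 10⁻⁴ M. Its working time came to 41.9 h, and the load, whose formula holds no G, stayed as it was, so its warm stretch reckoned at 7.54%. That flask ended at 8.05%, which is 0.438 of the X in eta where the working times stand at 0.403, with 79% of its J still unbound.

The constants used here were chosen freely; the result is computed.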